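**A direct plan and its weak points**

A direct plan would set C8 by an asymmetric Baeyer–Villiger desymmetrisation of 4-butylcyclohexanone (A1) to lactone A2, open A2 and brominate to the Weinreb amide bromide A3, make bromofuran A4, extend it to pentenylfuran A5 by Negishi coupling, join A5 to A3 by hydroboration/alkyl–alkyl Suzuki coupling, and reduce the amide to the aldehyde.
- Weak: the desymmetrising ring expansion A1 → A2 would have to tell apart two identical CH2CH2 arms beside a small, flexible n-butyl group; the enantiomeric purity of C8 would be uncertain, and the oily intermediates could not upgrade it.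
- Weak: the furan bromination to A4; an electron-rich 2-bromofuran with an activated CH2CO2Me arm would decompose easily and could brominate at that CH2.
- Weak: the late alkyl–alkyl Suzuki coupling with the unactivated bromide A3 (β-hydride elimination, chiral fragment limiting); it would form C5–C6, remote from C8, so three steps would be spent on the chiral piece without joining the fragments at the stereocentre.

**Retrosynthetic overview of the new route**

- Numbering: side chain C1 (on furan C5) to C11 (CHO). C8, the only stereocentre, carries three saturated arms and lies γ to the aldehyde carbon.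
- Last cut, C10–C11: the aldehyde carbon is CO, added by linear hydroformylation to a C9=C10 vinyl group, which makes C8 the allylic carbon of a terminal alkene.
- Key cut, C7–C8: a copper-catalysed enantioselective γ-selective (SN2') allyl–alkyl coupling joins the 9-BBN adduct of an achiral heptenylfuran acetate to achiral (Z)-1-chlorohept-2-ene, whose γ-carbon already bears the butyl group, and creates C8 in the same event.
- The furan is the only ring and is bought as furan; its two arms are put on by two successive α-metalations (alkylation at one α-carbon, zincation/coupling with bromoacetate at the other).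
- The design therefore needs no desymmetrisation, no halofuran, no coupling remote from the stereocentre and no protecting-group or amide/redox steps.

Key step: step 5

Assumption: (R)-DTBM-SEGPHOS is written for the key step on the understanding that the ligand antipode is chosen to deliver the alkyl group to the face of C8 that gives the (R)-alkene; if the sense of induction is the opposite, the (S)-ligand is used and nothing else changes.

**Route**

Step 1
Reactants: 1 furan; 2 7-bromohept-1-ene
Product: 4 2-(hept-6-en-1-yl)furan, via furan-2-yllithium 3 (not isolated)
Conditions: furan (1.3 equiv), n-BuLi (1.0 equiv), THF, −78 → 0 °C; then 2, THF, 0 °C → rt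
Reagents that add atoms: none
Why: Furan is lithiated at C2, its most acidic position next to the ring oxygen, and the furyllithium is alkylated by the primary bromide in an SN2 reaction (α-lithiation/alkylation), to which the remote terminal alkene is inert.

Step 2
Reactants: 4 2-(hept-6-en-1-yl)furan; 5 methyl bromoacetate
Product: 8 methyl 2-[5-(hept-6-en-1-yl)furan-2-yl]acetate, via 5-(hept-6-en-1-yl)furan-2-yllithium 6 (not isolated), via chloro[5-(hept-6-en-1-yl)furan-2-yl]zinc 7 (not isolated)
Conditions: n-BuLi, THF, −78 → 0 °C; ZnCl2, THF, 0 °C → rt; then 5, Ni(acac)2 (5 mol%), PPh3 (5 mol%), THF, rt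
Reagents that add atoms: none
Why: The only free α-position of 4 is lithiated selectively, transmetalation to zinc gives a nucleophile too mild to attack the ester, and the nickel-catalysed Negishi-type coupling of a heteroarylzinc chloride with an α-bromoacetate should form the ring–CH2CO2Me bond without touching the terminal alkene.

Step 3
Reactants: 9 hept-2-yn-1-ol
Product: 10 (Z)-hept-2-en-1-ol
Conditions: H2 (1 atm), Pd/CaCO3 poisoned with Pb(OAc)2, quinoline, EtOAc, rt
Reagents that add atoms: none
Why: Lindlar semihydrogenation adds H2 syn to the alkyne on the poisoned palladium surface and should stop at the (Z)-alkene, which fixes the alkene geometry that the key step needs.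

Step 4
Reactants: 10 (Z)-hept-2-en-1-ol
Product: 11 (Z)-1-chlorohept-2-ene
Conditions: NCS, Me2S, CH2Cl2, −20 → 0 °C
Reagents that add atoms: N-chlorosuccinimide, ClN1C(=O)CCC1=O
Why: In this Corey–Kim-type chlorination the alkoxysulfonium salt formed from 10 is displaced by chloride in an SN2 reaction at the primary carbon, so neither allylic transposition nor loss of the (Z) geometry is expected.

Step 5
Reactants: 8 methyl 2-[5-(hept-6-en-1-yl)furan-2-yl]acetate; 11 (Z)-1-chlorohept-2-ene
Product: 13 methyl 2-[5-[(8R)-8-ethenyldodecyl]furan-2-yl]acetate, via B-alkyl-9-BBN borane 12 (not isolated)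
Conditions: 8 (1.5 equiv), (9-BBN-H)2 (0.75 equiv), 1,4-dioxane, 60 °C; then CuOTf·(toluene)0.5 (10 mol%), (R)-DTBM-SEGPHOS (10 mol%), KOMe (1.5 equiv), 11 (1.0 equiv), 1,4-dioxane/CH2Cl2, 15 °C
Reagents that add atoms: none
Why: 9-BBN adds anti-Markovnikov to the terminal alkene of 8 only; methoxide then turns borane 12 into a borate that transfers its primary alkyl group to the bisphosphine-bound monovalent copper, and the alkylcopper attacks the γ-carbon (C8) of the alkene of 11 with loss of chloride, either by addition–elimination or through a trivalent copper σ-allyl that eliminates reductively before it can isomerise, which forms the C7–C8 bond. The closest known reaction type is the copper-catalysed enantioselective γ-selective allyl–alkyl coupling of alkyl-9-BBN reagents with (Z)-configured primary allyl chlorides, which gives terminal alkenes whose allylic stereocentre carries only sp3 alkyl groups. No ring is closed. The new stereocentre C8 is controlled by the catalyst alone: the C2-symmetric bisphosphine on copper selects one of the two enantiotopic faces of the γ-carbon of the achiral (Z)-alkene, and the (Z) geometry set in step 3 is the substrate feature on which this face selection rests. The step needs γ over α regioselectivity, which the unhindered CH2Cl terminus and the non-equilibrating copper allyl should secure, and chemoselectivity towards the methyl ester, which is secured by 9-BBN (inert to the ester and the furan here), by matching the alkoxide to the borane so that little free base remains, and by the choice of methoxide, so that any ester exchange is degenerate. Two achiral alkenes should thus give in one operation the chain C1–C10 with its butyl branch and the only stereocentre of the target.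

Step 6
Reactants: 13 methyl 2-[5-[(8R)-8-ethenyldodecyl]furan-2-yl]acetate
Product: 14 methyl 2-[5-[(8R)-8-butyl-11-oxoundecyl]furan-2-yl]acetate
Conditions: CO/H2 (1:1, 10 bar), Rh(acac)(CO)2 (1 mol%), Xantphos (3 mol%), toluene, 70 °C
Reagents that add atoms: carbon monoxide, [C-]#[O+]
Why: Rhodium-catalysed hydroformylation with the wide-bite-angle diphosphine Xantphos should deliver the formyl group to the terminal carbon C10, a preference that the branch at C8 reinforces, so that C11 arrives as the aldehyde with no redox adjustment, while C8 is not a reacting centre and the furan and the ester are inert to CO/H2 under these conditions.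

**Compound list**

1 | furan | c1ccoc1 | starting material
2 | 7-bromohept-1-ene | C=CCCCCCBr | starting material
3 | furan-2-yllithium | [Li]c1ccco1 | intermediate (not isolated)
4 | 2-(hept-6-en-1-yl)furan | C=CCCCCCc1ccco1 | intermediate
5 | methyl bromoacetate | COC(=O)CBr | starting material
6 | 5-(hept-6-en-1-yl)furan-2-yllithium | [Li]c1ccc(CCCCCC=C)o1 | intermediate (not isolated)
7 | chloro[5-(hept-6-en-1-yl)furan-2-yl]zinc | Cl[Zn]c1ccc(CCCCCC=C)o1 | intermediate (not isolated)
8 | methyl 2-[5-(hept-6-en-1-yl)furan-2-yl]acetate | COC(=O)Cc1ccc(CCCCCC=C)o1 | intermediate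
9 | hept-2-yn-1-ol | CCCCC#CCO | starting material
10 | (Z)-hept-2-en-1-ol | CCCC/C=C\CO | intermediate
11 | (Z)-1-chlorohept-2-ene | CCCC/C=C\CCl | intermediate
12 | methyl 2-[5-[7-(9-borabicyclo[3.3.1]nonan-9-yl)heptyl]furan-2-yl]acetate | COC(=O)Cc1ccc(CCCCCCCB2C3CCCC2CCC3)o1 | intermediate (not isolated)
13 | methyl 2-[5-[(8R)-8-ethenyldodecyl]furan-2-yl]acetate | CCCC[C@@H](C=C)CCCCCCCc1ccc(CC(=O)OC)o1 | intermediate
14 | methyl 2-[5-[(8R)-8-butyl-11-oxoundecyl]furan-2-yl]acetate | CCCC[C@@H](CCC=O)CCCCCCCc1ccc(CC(=O)OC)o1 | target

**Step count and risks**

Total step count: 6. Longest linear sequence: 4 (steps 1, 2, 5, 6; the branch through steps 3, 4, 5, 6 is equally long).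

Steps most likely to fail:

1. Step 5 (key step). The two faces of C8 may be told apart less well on this long-chain pair than hoped. Residual alkoxide may also divert material by deprotonation of the furyl–CH2–ester position followed by allylation there, or by direct α-substitution of the chloride. The fallback is a nickel-catalysed stereoconvergent γ-alkylation; it sets out from 8 (as its borane 12) and comes back to the route at 14.
   - Racemic 5-butyloxolan-2-one F1 (γ-octalactone, purchased) would be opened with SOCl2 and catalytic ZnCl2 to racemic 4-chlorooctanoyl chloride F2.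
   - F2 would be amidated with Ph2NH/Et3N to racemic 4-chloro-N,N-diphenyloctanamide F3.
   - Alkyl–alkyl Suzuki coupling of F3 with 12 (NiBr2·diglyme, a chiral N,N'-dimethyl-1,2-diarylethane-1,2-diamine, KOMe/MeOH as borane activator, i-Pr2O, rt) should give methyl 2-[5-[(8R)-8-butyl-11-(diphenylamino)-11-oxoundecyl]furan-2-yl]acetate F4. The amide oxygen directs the nickel, and both enantiomers of the chloride converge through a common alkyl radical.
   - Cp2Zr(H)Cl in THF would reduce the tertiary amide of F4 to the aldehyde 14 without touching the methyl ester.

2. Step 6. Reversible rhodium hydride addition could move the double bond into C8 before the formyl group is attached, which would erode the stereocentre or leave an unreactive trisubstituted alkene, and some branched aldehyde could form. The fallback is a stoichiometric borane carbonylation; it sets out from 13 and comes back at 14.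
   - Hydroboration of the vinyl group with 9-BBN (THF, rt) would give methyl 2-[5-[(8R)-8-[2-(9-borabicyclo[3.3.1]nonan-9-yl)ethyl]dodecyl]furan-2-yl]acetate F5. Its regiochemistry is fixed by sterics, with no metal hydride able to walk along the chain.
   - Reductive carbonylation of F5 (CO, 1 atm, K[HB(O-i-Pr)3], THF, 0 °C) and buffered H2O2 oxidation would release 14.

3. Step 2. The furylzinc chloride may undergo halogen–zinc exchange with the bromoacetate (homocoupling and protonated furan) in place of cross-coupling. The fallback is a hydroxyalkylation/deoxygenation sequence; it sets out from 4 and comes back at 8.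
   - Friedel–Crafts hydroxyalkylation of 4 at its free α-position with methyl glyoxylate (Yb(OTf)3 cat., CH2Cl2, 0 °C) would give racemic methyl 2-[5-(hept-6-en-1-yl)furan-2-yl]-2-hydroxyacetate F6.
   - Acetylation (Ac2O, pyridine, DMAP) would give racemic methyl 2-acetoxy-2-[5-(hept-6-en-1-yl)furan-2-yl]acetate F7.
   - Reductive removal of the α-acetoxy group with SmI2 (THF/MeOH, −78 °C) would give 8.

**Further compounds**

F1 | step 5 | 5-butyloxolan-2-one (racemic) | CCCCC1CCC(=O)O1
F2 | step 5 | 4-chlorooctanoyl chloride (racemic) | CCCCC(Cl)CCC(Cl)=O
F3 | step 5 | 4-chloro-N,N-diphenyloctanamide (racemic) | CCCCC(Cl)CCC(=O)N(c1ccccc1)c1ccccc1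
F4 | step 5 | methyl 2-[5-[(8R)-8-butyl-11-(diphenylamino)-11-oxoundecyl]furan-2-yl]acetate | CCCC[C@@H](CCC(=O)N(c1ccccc1)c1ccccc1)CCCCCCCc1ccc(CC(=O)OC)o1
F5 | step 6 | methyl 2-[5-[(8R)-8-[2-(9-borabicyclo[3.3.1]nonan-9-yl)ethyl]dodecyl]furan-2-yl]acetate | CCCC[C@@H](CCB1C2CCCC1CCC2)CCCCCCCc1ccc(CC(=O)OC)o1
F6 | step 2 | methyl 2-[5-(hept-6-en-1-yl)furan-2-yl]-2-hydroxyacetate (racemic) | COC(=O)C(O)c1ccc(CCCCCC=C)o1
F7 | step 2 | methyl 2-acetoxy-2-[5-(hept-6-en-1-yl)furan-2-yl]acetate (racemic) | COC(=O)C(OC(C)=O)c1ccc(CCCCCC=C)o1
A1 | direct plan | 4-butylcyclohexanone | CCCCC1CCC(=O)CC1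
A2 | direct plan | (5S)-5-butyloxepan-2-one | CCCC[C@@H]1CCOC(=O)CC1
A3 | direct plan | (4S)-4-(2-bromoethyl)-N-methoxy-N-methyloctanamide | CCCC[C@@H](CCC(=O)N(C)OC)CCBr
A4 | direct plan | methyl 2-(5-bromofuran-2-yl)acetate | COC(=O)Cc1ccc(Br)o1
A5 | direct plan | methyl 2-[5-(pent-4-en-1-yl)furan-2-yl]acetate | COC(=O)Cc1ccc(CCCC=C)o1
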